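## Retrosynthetic overview

- The target is an achiral depside. Ring A (3-chloro-2-hydroxy-4-methoxy-6-pentylbenzoyl) is esterified to the oxygen on C4 of ring B (olivetolic acid). No ring is built, because both benzene rings come from olivetol.
- The strategy rests on the single carbonyl carbon between ring A C1 and the oxygen on ring B C4. It is supplied by CO, so C1–C(=O) and C(=O)–O are cut together, leaving an aryl iodide and a phenol.
- The ring A iodide goes back to 2-chloro-1,3-dimethoxy-5-pentylbenzene, which has a mirror plane through C–Cl and C–pentyl. Its two ring CH positions are the same, so iodination defines C1 with no regiochemical choice. Chlorine is placed earlier by lithiation between the two methoxy groups.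
- The ring B partner is benzyl olivetolate, made by carboxylating olivetol and benzylating the carboxylate.
- After the union, BCl3 removes only the ring A C2 methyl ether beside the ester carbonyl, and hydrogenolysis frees the ring B acid.

Key step: step 6

Remark: the target has no stereocentre. Ring A is numbered from the carbon bearing the ester carbonyl (C1), and ring B from the carbon bearing the carboxyl group (C1).

## Route

Step 1
Reactants: 1 olivetol (5-pentylbenzene-1,3-diol)
Product: 2 1,3-dimethoxy-5-pentylbenzene
Conditions: MeI (2.5 equiv), K2CO3 (3 equiv), acetone, reflux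
Reagents that add atoms: iodomethane, CI
Why: Williamson ether synthesis, in which K2CO3 forms both phenoxides and each displaces iodide from MeI by SN2, with no other nucleophilic site in the molecule.

Step 2
Reactants: 2 1,3-dimethoxy-5-pentylbenzene
Product: 4 2-chloro-1,3-dimethoxy-5-pentylbenzene, via aryllithium 3 (not isolated)
Conditions: n-BuLi (1.1 equiv), THF, 0 °C to rt; then C2Cl6 (1.2 equiv), THF, −78 °C to rt
Reagents that add atoms: hexachloroethane, ClC(Cl)(Cl)C(Cl)(Cl)Cl; n-butyllithium, [Li]CCCC (supplies the lithium of 3 only)
Why: Directed ortho-metalation removes the ring proton flanked by both methoxy groups, the most acidic and doubly coordinated site, and the aryllithium then takes a chlorine from C2Cl6, fixing chlorine at a position that direct electrophilic chlorination would not single out.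

Step 3
Reactants: 4 2-chloro-1,3-dimethoxy-5-pentylbenzene
Product: 5 3-chloro-1-iodo-2,4-dimethoxy-6-pentylbenzene
Conditions: NIS (1.0 equiv), CF3CO2H (0.2 equiv), MeCN, 0 °C to rt, dark
Reagents that add atoms: N-iodosuccinimide, O=C1CCC(=O)N1I
Why: Electrophilic aromatic iodination with acid-activated NIS can give only one monoiodide, because the two open positions are mirror-related and each lies ortho to one methoxy group and para to the other, and the second iodination should be slower once the methoxy group between Cl and iodine is twisted out of conjugation.

Step 4
Reactants: 1 olivetol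
Product: 6 olivetolic acid (2,4-dihydroxy-6-pentylbenzoic acid)
Conditions: Mg(OCO2CH3)2 (2 M in DMF, excess), 120 °C, N2; then cold aq. HCl, 0 °C
Reagents that add atoms: magnesium bis(methyl carbonate), COC(=O)[O-].COC(=O)[O-].[Mg+2]
Why: Kolbe–Schmitt-type carboxylation, in which the magnesium phenoxide delivers CO2 to the ortho carbon that is also para to the second hydroxy group, and the resulting magnesium salicylate chelate holds the otherwise reversible carboxylation in place until the cold acid work-up.

Step 5
Reactants: 6 olivetolic acid; 7 benzyl bromide
Product: 8 benzyl olivetolate (benzyl 2,4-dihydroxy-6-pentylbenzoate)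
Conditions: BnBr (1.05 equiv), KHCO3 (1.2 equiv), DMF, rt
Reagents that add atoms: benzyl bromide 7, BrCc1ccccc1
Why: SN2 O-alkylation of a carboxylate, since KHCO3 deprotonates only the carboxylic acid and leaves both phenols neutral, and room temperature avoids decarboxylation of the acid.

Step 6
Reactants: 5 3-chloro-1-iodo-2,4-dimethoxy-6-pentylbenzene; 8 benzyl olivetolate (1.2 equiv); 9 carbon monoxide
Product: 10 benzyl 4-[(3-chloro-2,4-dimethoxy-6-pentylbenzoyl)oxy]-2-hydroxy-6-pentylbenzoate
Conditions: CO (1 atm, balloon), Pd(OAc)2 (5 mol %), Xantphos (6 mol %), Et3N (2 equiv), toluene, 90 °C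
Reagents that add atoms: carbon monoxide 9, [C-]#[O+]
Why: Zerovalent palladium, formed in the flask from Pd(OAc)2 and Xantphos, adds oxidatively to the carbon–iodine bond of 5, CO inserts into the aryl–palladium bond (a migration that the two ortho groups favour by relief of strain), and the phenoxide of 8 replaces iodide on the divalent aroylpalladium before C–O reductive elimination releases 10 and returns the catalyst. The closest known reaction type is the palladium-catalysed aryloxycarbonylation of aryl iodides with phenols under one atmosphere of CO with a wide-bite-angle bisphosphine. The step forms two skeletal bonds, ring A C1–C(=O) and C(=O)–O on ring B C4, closes no ring and creates no stereocentre. Because the C–O bond forms in the coordination sphere of the metal, no nucleophile has to approach an acyl carbon shielded by the C2 methoxy and C6 pentyl groups. Selectivity between the halogens rests on the much weaker carbon–iodine bond, as the C–Cl bond sits between two methoxy groups on an electron-rich ring and this catalyst does not activate it at 90 °C. Selectivity between the phenols rests on the 4-OH of 8 being free, unhindered and more acidic (para to the ester), whereas the 2-OH is hydrogen-bonded to the benzyl ester carbonyl and crowded by it, and a slight excess of 8 guards against a second acylation.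

Step 7
Reactants: 10 benzyl 4-[(3-chloro-2,4-dimethoxy-6-pentylbenzoyl)oxy]-2-hydroxy-6-pentylbenzoate
Product: 11 benzyl 4-[(3-chloro-2-hydroxy-4-methoxy-6-pentylbenzoyl)oxy]-2-hydroxy-6-pentylbenzoate
Conditions: BCl3 (1 M in CH2Cl2, 3 equiv), CH2Cl2, −78 °C to 0 °C; then H2O
Reagents that add atoms: none
Why: Chelation-controlled Lewis acid ether cleavage, in which boron is held in a six-membered chelate between the depside carbonyl oxygen and the ring A C2 methoxy oxygen so that chloride removes that methyl group by SN2, while the C4 methoxy group has no neighbouring carbonyl and survives at low temperature, and any partial loss of the benzyl group would only anticipate step 8.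

Step 8
Reactants: 11 benzyl 4-[(3-chloro-2-hydroxy-4-methoxy-6-pentylbenzoyl)oxy]-2-hydroxy-6-pentylbenzoate
Product: 12 4-[(3-chloro-2-hydroxy-4-methoxy-6-pentylbenzoyl)oxy]-2-hydroxy-6-pentylbenzoic acid (target)
Conditions: H2 (1 atm), Pd/C (10 wt % Pd), EtOAc, rt, no base, stopped after uptake of one equivalent
Reagents that add atoms: none
Why: Catalytic hydrogenolysis of a benzyl ester is fast under neutral conditions, whereas the chloride on the electron-rich ring A is reduced only slowly without base, and the non-nucleophilic solvent protects the depside ester from alcoholysis.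

## Compound list

| No. | Name | SMILES | Role |
|---|---|---|---|
| 1 | olivetol | CCCCCc1cc(O)cc(O)c1 | starting material |
| 2 | 1,3-dimethoxy-5-pentylbenzene | CCCCCc1cc(OC)cc(OC)c1 | intermediate |
| 3 | 2-lithio-1,3-dimethoxy-5-pentylbenzene (aryllithium, not isolated) | CCCCCc1cc(OC)c([Li])c(OC)c1 | intermediate |
| 4 | 2-chloro-1,3-dimethoxy-5-pentylbenzene | CCCCCc1cc(OC)c(Cl)c(OC)c1 | intermediate |
| 5 | 3-chloro-1-iodo-2,4-dimethoxy-6-pentylbenzene | CCCCCc1cc(OC)c(Cl)c(OC)c1I | intermediate |
| 6 | olivetolic acid | CCCCCc1cc(O)cc(O)c1C(=O)O | intermediate |
| 7 | benzyl bromide | BrCc1ccccc1 | starting material |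
| 8 | benzyl olivetolate | CCCCCc1cc(O)cc(O)c1C(=O)OCc1ccccc1 | intermediate |
| 9 | carbon monoxide | [C-]#[O+] | starting material |
| 10 | benzyl 4-[(3-chloro-2,4-dimethoxy-6-pentylbenzoyl)oxy]-2-hydroxy-6-pentylbenzoate | CCCCCc1cc(OC(=O)c2c(CCCCC)cc(OC)c(Cl)c2OC)cc(O)c1C(=O)OCc1ccccc1 | intermediate |
| 11 | benzyl 4-[(3-chloro-2-hydroxy-4-methoxy-6-pentylbenzoyl)oxy]-2-hydroxy-6-pentylbenzoate | CCCCCc1cc(OC(=O)c2c(CCCCC)cc(OC)c(Cl)c2O)cc(O)c1C(=O)OCc1ccccc1 | intermediate |
| 12 | 4-[(3-chloro-2-hydroxy-4-methoxy-6-pentylbenzoyl)oxy]-2-hydroxy-6-pentylbenzoic acid | CCCCCc1cc(OC(=O)c2c(CCCCC)cc(OC)c(Cl)c2O)cc(O)c1C(=O)O | target |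

Total step count: 8
Longest linear sequence: 6 (steps 1, 2, 3, 6, 7, 8)

## Steps most likely to fail

**1. Step 6.**
- Risk: capture of the crowded aroylpalladium by the weakly nucleophilic phenol may be slower than catalyst decay under CO or reduction of the arylpalladium. Conversion would then stall, or the iodide would be lost by protodeiodination.
- Fallback, from 5 back to 10: iodine–magnesium exchange of 5 with i-PrMgCl·LiCl in THF at −20 °C should give the arylmagnesium chloride F1. Quenching with CO2 gas and acidifying gives 3-chloro-2,4-dimethoxy-6-pentylbenzoic acid F2. Trifluoroacetic anhydride in toluene at rt converts it into the mixed trifluoroacetic anhydride F3. This ionises readily to a linear, electron-rich acylium ion that is little affected by the ortho groups, and it acylates the free 4-OH of 8 to give 10, as in the classical depside condensation.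

**2. Step 4.**
- Risk: carboxylation may occur at the carbon between the two hydroxy groups, or the product may lose CO2 during heating or acid work-up.
- Fallback, from 1 back to 6: Vilsmeier–Haack formylation (POCl3, DMF, 0 °C to rt) attacks the position para to one hydroxy group and next to the pentyl chain and should give the aryl iminium chloride F4. Water hydrolyses it to 2,4-dihydroxy-6-pentylbenzaldehyde F5. Pinnick oxidation (NaClO2, NaH2PO4, DMSO–H2O, 0 °C to rt, with DMSO scavenging hypochlorite) then gives 6 without a hot carboxylation equilibrium.

**3. Step 8.**
- Risk: reductive loss of the ring A chlorine may compete with debenzylation on the palladium surface.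
- Fallback, from 11 back to 12: the benzyl ester is cleaved without hydrogen by Lewis acid debenzylation with BCl3 (3 equiv) and pentamethylbenzene (3 equiv) in CH2Cl2 at −78 °C. Boron bound to the ring B 2-oxygen and the ester carbonyl activates the benzyl–oxygen bond. Pentamethylbenzene takes up the benzyl cation before it can alkylate either electron-rich ring, and aqueous work-up gives 12. No compound outside the list is made on this path (entry F0).

## Further compounds

F1 | step 6 | (3-chloro-2,4-dimethoxy-6-pentylphenyl)magnesium chloride | CCCCCc1cc(OC)c(Cl)c(OC)c1[Mg]Cl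
F2 | step 6 | 3-chloro-2,4-dimethoxy-6-pentylbenzoic acid | CCCCCc1cc(OC)c(Cl)c(OC)c1C(=O)O
F3 | step 6 | 3-chloro-2,4-dimethoxy-6-pentylbenzoic trifluoroacetic anhydride | CCCCCc1cc(OC)c(Cl)c(OC)c1C(=O)OC(=O)C(F)(F)F
F4 | step 4 | (2,4-dihydroxy-6-pentylbenzylidene)dimethylammonium chloride | CCCCCc1cc(O)cc(O)c1C=[N+](C)C.[Cl-]
F5 | step 4 | 2,4-dihydroxy-6-pentylbenzaldehyde | CCCCCc1cc(O)cc(O)c1C=O
F0 | step 8 | none | none
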